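**Retrosynthetic overview**
- The target is three coumarins: central unit A, unit B joined by its C8 to C6 of A, and unit C joined by its C3 through oxygen to C7 of A. The C7(A)–O–C3(C) ether and the pyranone of unit C are traced to a Perkin condensation of the ring-A 7-oxyacetic acid with 2,4-dihydroxybenzaldehyde; O-demethylation of unit B is last.
- The pyranone of unit A (O1–C2–C3–C4) is traced to Wittig olefination and lactonisation of a 2,4-dihydroxybenzaldehyde.
- The plan rests on the benzene ring of unit A (C4a, C5, C6, C7, C8, C8a): it is a resorcinol ring with oxygens on C7 and C8a, the C4 carbon on C4a and unit B on C6. This is the pattern delivered by a 4-aryl-1,3-dioxygenated butadiene and propynal, so the ring is built on unit B by [4+2] benzannulation (new bonds C5–C6 and C4a–C8a) and the crowded C6(A)–C8(B) aryl–aryl bond is never made by coupling.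
- The diene is traced to umbelliferone: the future C6 of ring A enters as the benzylic carbon of an 8-allyl group (O-allylation, Claisen), which is cut to the arylacetic acid, homologated with Meldrum's acid and silylated twice.
- Ring order: unit B (bought) → benzene ring of A → pyranone of A → pyranone of C (its benzene ring bought).

Key step: step 9

Remark: the target has no stereocentre; the C6(A)–C8(B) axis has only oxygen and hydrogen substituents in its ortho positions and is treated as freely rotating, so no stereocontrol is planned.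

**Route**

Step 1
Reactants: 1 umbelliferone (7-hydroxychromen-2-one); 2 allyl bromide
Product: 3 7-(allyloxy)chromen-2-one
Conditions: K2CO3, acetone, reflux
Reagents that add atoms: none
Why: Williamson O-alkylation (SN2) of the acidic 7-phenol by the allylic bromide under carbonate conditions that leave the lactone closed.

Step 2
Reactants: 3 7-(allyloxy)chromen-2-one
Product: 4 8-allyl-7-hydroxychromen-2-one
Conditions: N,N-diethylaniline, reflux (ca. 215 °C), N2; the minor 6-allyl isomer removed by crystallisation or chromatography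
Reagents that add atoms: none
Why: Aromatic Claisen [3,3] rearrangement, expected to go mainly to C8 because the C7–C8 bond of the coumarin has the higher double-bond character.

Step 3
Reactants: 4 8-allyl-7-hydroxychromen-2-one
Product: 5 8-allyl-7-methoxychromen-2-one
Conditions: MeI, K2CO3, acetone, reflux
Reagents that add atoms: iodomethane, CI
Why: Williamson methylation gives a methyl ether that should withstand the silyl triflate, heat, acid and anhydride used later and is removed by BBr3 in the last step.

Step 4
Reactants: 5 8-allyl-7-methoxychromen-2-one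
Product: 6 2-(7-methoxy-2-oxochromen-8-yl)acetaldehyde
Conditions: OsO4 (cat.), NaIO4, 2,6-lutidine, dioxane–H2O, rt
Reagents that add atoms: osmium tetroxide, O=[Os](=O)(=O)=O; sodium periodate (stoichiometric oxygen source), [Na+].[O-]I(=O)(=O)=O
Why: Lemieux–Johnson cleavage, in which OsO4 should dihydroxylate the isolated terminal alkene much faster than the electron-poor conjugated C3=C4 bond of the coumarin and periodate cleaves the diol.

Step 5
Reactants: 6 2-(7-methoxy-2-oxochromen-8-yl)acetaldehyde
Product: 7 2-(7-methoxy-2-oxochromen-8-yl)acetic acid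
Conditions: NaClO2, NaH2PO4, 2-methyl-2-butene, t-BuOH–H2O, rt
Reagents that add atoms: sodium chlorite, [Na+].[O-]Cl=O
Why: Pinnick oxidation is selective for the aldehyde, and the alkene scavenger removes hypochlorous acid before it can chlorinate the electron-rich arene.

Step 6
Reactants: 7 2-(7-methoxy-2-oxochromen-8-yl)acetic acid; 8 Meldrum's acid (2,2-dimethyl-1,3-dioxane-4,6-dione)
Product: 10 methyl 4-(7-methoxy-2-oxochromen-8-yl)-3-oxobutanoate, via acyl Meldrum's acid 9 (not isolated)
Conditions: DCC, DMAP, CH2Cl2, 0 °C → rt, filter; then MeOH, reflux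
Reagents that add atoms: methanol, CO
Why: Oikawa–Yonemitsu homologation, in which carbodiimide-mediated C-acylation of Meldrum's acid is followed by methanolysis with loss of acetone and CO2 to give the beta-keto ester.

Step 7
Reactants: 10 methyl 4-(7-methoxy-2-oxochromen-8-yl)-3-oxobutanoate
Product: 11 7-methoxy-8-[(1Z,3E)-4-methoxy-2,4-bis(trimethylsilyloxy)buta-1,3-dien-1-yl]chromen-2-one (the 4-aryl-1-methoxy-1,3-bis(trimethylsilyloxy)buta-1,3-diene; the geometry at the ketene acetal end is of no consequence)
Conditions: Me3SiOTf (2.3 equiv), Et3N (3 equiv), Et2O, 0 °C → rt; anhydrous work-up (pentane extraction), used crude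
Reagents that add atoms: trimethylsilyl trifluoromethanesulfonate, C[Si](C)(C)OS(=O)(=O)C(F)(F)F
Why: Twofold O-silylation by soft enolisation, in which the ketone is silylated first and the ester oxygen second with removal of the acidic benzylic gamma-hydrogen, so no strong base that could attack the coumarin is needed and the aryl group should sit cis to the silyloxy group, on the outside of the s-cis diene.

Step 8
Reactants: 12 propargyl alcohol (prop-2-yn-1-ol)
Product: 13 propynal
Conditions: CrO3, H2SO4, H2O, 2–10 °C, ca. 50 mmHg, distilled into traps at −78 °C; dried and used at once as a toluene solution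
Reagents that add atoms: none
Why: Chromic acid oxidation of the primary propargylic alcohol, with the volatile aldehyde distilled out under reduced pressure as it forms so that over-oxidation and polymerisation are limited.

Step 9
Reactants: 11 7-methoxy-8-[(1Z,3E)-4-methoxy-2,4-bis(trimethylsilyloxy)buta-1,3-dien-1-yl]chromen-2-one; 13 propynal
Product: 16 2,4-dihydroxy-5-(7-methoxy-2-oxochromen-8-yl)benzaldehyde, via cyclohexadiene cycloadduct 14 (not isolated), via bis(trimethylsilyl) ether 15 (not isolated)
Conditions: 13 (2 equiv), BHT (trace), toluene, −20 °C → rt (50 °C if conversion stalls); then 1 M HCl, THF, rt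
Reagents that add atoms: none
Why: The electron-rich diene 11 and the electron-poor alkyne of 13 should combine in an asynchronous, normal-electron-demand [4+2] cycloaddition in which the nucleophilic diene terminus carrying unit B bonds first to the alkyne beta-carbon and the ketene acetal carbon then closes onto the formyl-bearing alpha-carbon, giving cyclohexa-1,4-diene 14. The six-membered carbocycle is thus closed by intermolecular cycloaddition, which forms the future C5–C6 and C4a–C8a bonds of ring A in one operation, and it becomes aromatic by 1,4-elimination of methanol from the mixed acetal carbon and the doubly allylic C–H (to 15), after which dilute acid removes both silyl groups. The closest known reaction type is the Diels–Alder benzannulation of Danishefsky-, Brassard- and Chan-type silyloxydienes with acetylenic esters, ketones and aldehydes to phenols and resorcinols. The two stereocentres of 14 are lost on aromatisation, so no stereocontrol is needed. The step needs regiocontrol, which the matched polarity of the two partners secures (the formyl group ends ortho to the oxygen from the ketene acetal carbon and para to the oxygen from the enol ether carbon), and chemoselectivity for C≡C over C=O, which the absence of any Lewis acid and the low starting temperature should secure because aldol or hetero-Diels–Alder attack on the aldehyde needs carbonyl activation. The coumarin C3=C4 bond is a far poorer dienophile than the ynal, and the (Z) geometry of the aryl enol ether keeps the bulky aryl group outside the s-cis diene.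

Step 10
Reactants: 16 2,4-dihydroxy-5-(7-methoxy-2-oxochromen-8-yl)benzaldehyde
Product: 18 7-hydroxy-6-(7-methoxy-2-oxochromen-8-yl)chromen-2-one, via ethyl cinnamate 17 (not isolated)
Conditions: Ph3P=CHCO2Et, N,N-diethylaniline, reflux (ca. 215 °C)
Reagents that add atoms: ethyl (triphenylphosphoranylidene)acetate, CCOC(=O)C=P(c1ccccc1)(c1ccccc1)c1ccccc1
Why: Wittig olefination followed in the same pot by thermal E/Z isomerisation and lactonisation with loss of ethanol is the standard conversion of salicylaldehydes into coumarins, and only the ortho hydroxyl can lactonise, so the 7-OH stays free.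

Step 11
Reactants: 18 7-hydroxy-6-(7-methoxy-2-oxochromen-8-yl)chromen-2-one
Product: 19 tert-butyl 2-{[6-(7-methoxy-2-oxochromen-8-yl)-2-oxochromen-7-yl]oxy}acetate
Conditions: BrCH2CO2t-Bu, K2CO3, acetone, 50 °C
Reagents that add atoms: tert-butyl bromoacetate, CC(C)(C)OC(=O)CBr
Why: Williamson etherification (SN2) of the only free phenol with an unhindered alpha-bromo ester, the tert-butyl ester being chosen so that the acid can be released without base.

Step 12
Reactants: 19 tert-butyl 2-{[6-(7-methoxy-2-oxochromen-8-yl)-2-oxochromen-7-yl]oxy}acetate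
Product: 20 2-{[6-(7-methoxy-2-oxochromen-8-yl)-2-oxochromen-7-yl]oxy}acetic acid
Conditions: CF3CO2H–CH2Cl2 (1:1), rt
Reagents that add atoms: none
Why: Acidolysis of the tert-butyl ester by loss of isobutene should leave both lactones and the methyl ether untouched.

Step 13
Reactants: 20 2-{[6-(7-methoxy-2-oxochromen-8-yl)-2-oxochromen-7-yl]oxy}acetic acid; 21 2,4-dihydroxybenzaldehyde
Product: 22 3-{[6-(7-methoxy-2-oxochromen-8-yl)-2-oxochromen-7-yl]oxy}-2-oxochromen-7-yl acetate
Conditions: NaOAc, Ac2O, 150 °C
Reagents that add atoms: acetic anhydride, CC(=O)OC(C)=O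
Why: Perkin condensation, in which the mixed anhydride of the aryloxyacetic acid acylates the ortho hydroxyl of the aldehyde and intramolecular aldol condensation with dehydration closes the pyranone of unit C with the aryloxy group on C3, while the para hydroxyl is acetylated.

Step 14
Reactants: 22 3-{[6-(7-methoxy-2-oxochromen-8-yl)-2-oxochromen-7-yl]oxy}-2-oxochromen-7-yl acetate
Product: 23 7-hydroxy-3-{[6-(7-methoxy-2-oxochromen-8-yl)-2-oxochromen-7-yl]oxy}chromen-2-one
Conditions: HCl (cat.), MeOH–THF, 50 °C
Reagents that add atoms: none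
Why: Acid-catalysed transesterification removes the aryl acetate as methyl acetate, and the coumarin lactones are stable in acidic methanol.

Step 15
Reactants: 23 7-hydroxy-3-{[6-(7-methoxy-2-oxochromen-8-yl)-2-oxochromen-7-yl]oxy}chromen-2-one
Product: 24 7-hydroxy-8-{7-[(7-hydroxy-2-oxochromen-3-yl)oxy]-2-oxochromen-6-yl}chromen-2-one (target)
Conditions: BBr3 (excess, ca. 8 equiv), CH2Cl2, −78 °C → rt; then H2O
Reagents that add atoms: none
Why: Lewis-acid ether cleavage, in which BBr3 binds the methyl ether oxygen and bromide attacks the methyl carbon (SN2), whereas the diaryl ether offers no sp3 carbon and the lactones are regenerated on aqueous work-up.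

**Compound list**
1 | umbelliferone (7-hydroxychromen-2-one) | O=c1ccc2ccc(O)cc2o1 | starting material
2 | allyl bromide | C=CCBr | starting material
3 | 7-(allyloxy)chromen-2-one | C=CCOc1ccc2ccc(=O)oc2c1 | intermediate
4 | 8-allyl-7-hydroxychromen-2-one | C=CCc1c(O)ccc2ccc(=O)oc12 | intermediate
5 | 8-allyl-7-methoxychromen-2-one | C=CCc1c(OC)ccc2ccc(=O)oc12 | intermediate
6 | 2-(7-methoxy-2-oxochromen-8-yl)acetaldehyde | O=CCc1c(OC)ccc2ccc(=O)oc12 | intermediate
7 | 2-(7-methoxy-2-oxochromen-8-yl)acetic acid | OC(=O)Cc1c(OC)ccc2ccc(=O)oc12 | intermediate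
8 | Meldrum's acid (2,2-dimethyl-1,3-dioxane-4,6-dione) | CC1(C)OC(=O)CC(=O)O1 | starting material
9 | 5-[1-hydroxy-2-(7-methoxy-2-oxochromen-8-yl)ethylidene]-2,2-dimethyl-1,3-dioxane-4,6-dione (acyl Meldrum's acid, enol form) | CC1(C)OC(=O)C(=C(O)Cc2c(OC)ccc3ccc(=O)oc23)C(=O)O1 | intermediate
10 | methyl 4-(7-methoxy-2-oxochromen-8-yl)-3-oxobutanoate | COC(=O)CC(=O)Cc1c(OC)ccc2ccc(=O)oc12 | intermediate
11 | 7-methoxy-8-[(1Z,3E)-4-methoxy-2,4-bis(trimethylsilyloxy)buta-1,3-dien-1-yl]chromen-2-one | COc1ccc2ccc(=O)oc2c1/C=C(O[Si](C)(C)C)/C=C(\OC)O[Si](C)(C)C | intermediate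
12 | propargyl alcohol (prop-2-yn-1-ol) | C#CCO | starting material
13 | propynal | C#CC=O | intermediate
14 | 6-methoxy-3-(7-methoxy-2-oxochromen-8-yl)-4,6-bis(trimethylsilyloxy)cyclohexa-1,4-diene-1-carbaldehyde (mixture of diastereomers) | COC1(O[Si](C)(C)C)C=C(O[Si](C)(C)C)C(c2c(OC)ccc3ccc(=O)oc23)C=C1C=O | intermediate
15 | 5-(7-methoxy-2-oxochromen-8-yl)-2,4-bis(trimethylsilyloxy)benzaldehyde | O=Cc1cc(-c2c(OC)ccc3ccc(=O)oc23)c(O[Si](C)(C)C)cc1O[Si](C)(C)C | intermediate
16 | 2,4-dihydroxy-5-(7-methoxy-2-oxochromen-8-yl)benzaldehyde | O=Cc1cc(-c2c(OC)ccc3ccc(=O)oc23)c(O)cc1O | intermediate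
17 | ethyl (E)-3-[2,4-dihydroxy-5-(7-methoxy-2-oxochromen-8-yl)phenyl]prop-2-enoate | CCOC(=O)/C=C/c1cc(-c2c(OC)ccc3ccc(=O)oc23)c(O)cc1O | intermediate
18 | 7-hydroxy-6-(7-methoxy-2-oxochromen-8-yl)chromen-2-one | O=c1ccc2cc(-c3c(OC)ccc4ccc(=O)oc34)c(O)cc2o1 | intermediate
19 | tert-butyl 2-{[6-(7-methoxy-2-oxochromen-8-yl)-2-oxochromen-7-yl]oxy}acetate | CC(C)(C)OC(=O)COc1cc2oc(=O)ccc2cc1-c1c(OC)ccc2ccc(=O)oc12 | intermediate
20 | 2-{[6-(7-methoxy-2-oxochromen-8-yl)-2-oxochromen-7-yl]oxy}acetic acid | OC(=O)COc1cc2oc(=O)ccc2cc1-c1c(OC)ccc2ccc(=O)oc12 | intermediate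
21 | 2,4-dihydroxybenzaldehyde | O=Cc1ccc(O)cc1O | starting material
22 | 3-{[6-(7-methoxy-2-oxochromen-8-yl)-2-oxochromen-7-yl]oxy}-2-oxochromen-7-yl acetate | CC(=O)Oc1ccc2cc(Oc3cc4oc(=O)ccc4cc3-c3c(OC)ccc4ccc(=O)oc34)c(=O)oc2c1 | intermediate
23 | 7-hydroxy-3-{[6-(7-methoxy-2-oxochromen-8-yl)-2-oxochromen-7-yl]oxy}chromen-2-one | Oc1ccc2cc(Oc3cc4oc(=O)ccc4cc3-c3c(OC)ccc4ccc(=O)oc34)c(=O)oc2c1 | intermediate
24 | 7-hydroxy-8-{7-[(7-hydroxy-2-oxochromen-3-yl)oxy]-2-oxochromen-6-yl}chromen-2-one | O=c1ccc2cc(-c3c(O)ccc4ccc(=O)oc34)c(Oc3cc4ccc(O)cc4oc3=O)cc2o1 | target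

**Step count**
Total: 15 steps. Longest linear sequence: 14 steps (steps 1–7 and 9–15, from umbelliferone); step 8 is a one-step side branch.

**Steps most likely to fail**

1. Step 9. The cycloaddition may be outrun by addition of the diene to the formyl group, by polymerisation of the ynal, or by hydrolytic loss of the silyl groups from the diene; the twisted ortho,ortho-disubstituted aryl group may also slow bond formation at the diene terminus. The fallback makes the aryl–aryl bond by Suzuki–Miyaura coupling; it sets out from 1 and 21 and comes back at 16. Umbelliferone 1 would be iodinated at C8 (I2, KI, aqueous NH3) to 7-hydroxy-8-iodochromen-2-one F1 and methylated (MeI, K2CO3) to 8-iodo-7-methoxychromen-2-one F2. Aldehyde 21 would be brominated (Br2, AcOH) to 5-bromo-2,4-dihydroxybenzaldehyde F3, protected (MOMCl, i-Pr2NEt) as 5-bromo-2,4-bis(methoxymethoxy)benzaldehyde F4 and borylated (B2pin2, KOAc, PdCl2(dppf), dioxane, 90 °C) to 2,4-bis(methoxymethoxy)-5-(4,4,5,5-tetramethyl-1,3,2-dioxaborolan-2-yl)benzaldehyde F5. Coupling of F2 with F5 (Pd(OAc)2, SPhos, K3PO4, toluene–H2O, 90 °C) should give 5-(7-methoxy-2-oxochromen-8-yl)-2,4-bis(methoxymethoxy)benzaldehyde F6, and HCl in MeOH would remove both acetals to give 16.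

2. Step 13. At 150 °C in acetic anhydride the aldehyde may simply be acetylated on both hydroxyls without C–C bond formation, and the acid may decarboxylate or char. The fallback separates acylation from ring closure; it sets out from 20 and 21 and comes back at 23. Aldehyde 21 would be protected at its non-chelated 4-hydroxyl (MOMCl, K2CO3, acetone) to 2-hydroxy-4-(methoxymethoxy)benzaldehyde F7 and esterified with 20 (EDC·HCl, DMAP, CH2Cl2) to 2-formyl-5-(methoxymethoxy)phenyl 2-{[6-(7-methoxy-2-oxochromen-8-yl)-2-oxochromen-7-yl]oxy}acetate F8. DBU in MeCN should then close the pyranone by intramolecular aldol condensation to 7-(methoxymethoxy)-3-{[6-(7-methoxy-2-oxochromen-8-yl)-2-oxochromen-7-yl]oxy}chromen-2-one F9, and HCl in MeOH would give 23.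

3. Step 10. The (E)-cinnamate may fail to isomerise and lactonise, or the unprotected resorcinol aldehyde may decompose at 215 °C. The fallback uses Knoevenagel condensation and decarboxylation; it sets out from 16 and comes back at 18. Aldehyde 16 would be condensed with Meldrum's acid 8 (piperidinium acetate cat., EtOH, reflux) to 7-hydroxy-6-(7-methoxy-2-oxochromen-8-yl)-2-oxochromene-3-carboxylic acid F10, and decarboxylation (Cu powder, quinoline, 200 °C) would give 18.

**Further compounds**
F1 | step 9 | 7-hydroxy-8-iodochromen-2-one | O=c1ccc2ccc(O)c(I)c2o1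
F2 | step 9 | 8-iodo-7-methoxychromen-2-one | COc1ccc2ccc(=O)oc2c1I
F3 | step 9 | 5-bromo-2,4-dihydroxybenzaldehyde | O=Cc1cc(Br)c(O)cc1O
F4 | step 9 | 5-bromo-2,4-bis(methoxymethoxy)benzaldehyde | COCOc1cc(OCOC)c(C=O)cc1Br
F5 | step 9 | 2,4-bis(methoxymethoxy)-5-(4,4,5,5-tetramethyl-1,3,2-dioxaborolan-2-yl)benzaldehyde | COCOc1cc(OCOC)c(C=O)cc1B1OC(C)(C)C(C)(C)O1
F6 | step 9 | 5-(7-methoxy-2-oxochromen-8-yl)-2,4-bis(methoxymethoxy)benzaldehyde | COCOc1cc(OCOC)c(C=O)cc1-c1c(OC)ccc2ccc(=O)oc12
F7 | step 13 | 2-hydroxy-4-(methoxymethoxy)benzaldehyde | COCOc1ccc(C=O)c(O)c1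
F8 | step 13 | 2-formyl-5-(methoxymethoxy)phenyl 2-{[6-(7-methoxy-2-oxochromen-8-yl)-2-oxochromen-7-yl]oxy}acetate | COCOc1ccc(C=O)c(OC(=O)COc2cc3oc(=O)ccc3cc2-c2c(OC)ccc3ccc(=O)oc23)c1
F9 | step 13 | 7-(methoxymethoxy)-3-{[6-(7-methoxy-2-oxochromen-8-yl)-2-oxochromen-7-yl]oxy}chromen-2-one | COCOc1ccc2cc(Oc3cc4oc(=O)ccc4cc3-c3c(OC)ccc4ccc(=O)oc34)c(=O)oc2c1
F10 | step 10 | 7-hydroxy-6-(7-methoxy-2-oxochromen-8-yl)-2-oxochromene-3-carboxylic acid | OC(=O)c1cc2cc(-c3c(OC)ccc4ccc(=O)oc34)c(O)cc2oc1=O
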